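**Plan**
1. Retrosynthesis: the acetates, the C15 aldehyde, the 1,10-oxirane and the C13 methylene come off first. The core is then cut at C5–C6 together with the lactone O–C12 bond in one operation, then at C7–C8 (aldol), C1=C10 (olefination) and C3–C4/C4=C5 (malonate-derived iodoalkene).
2. Enabling feature (ring carbons C1–C10; C11–C13 on C7; C14 on C10; C15 on C4): C6 is both the carbinol carbon of the five-membered lactone (O–C6–C7–C11–C12) and the allylic carbon next to the ring-cis C4=C5 bond of the ten-membered carbocycle. An alkenyl metal at C5 adding to a C6 aldehyde therefore closes the carbocycle and leaves an alkoxide that reaches the C12 ester through C7.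
3. Forward: iodoalkene aldehyde (C1–C5, C15), then olefination adds C8–C10/C14, then the aldol adds C6, C7, C11, C12. The ten-membered ring closes first, the lactone second (same step), the oxirane last.
4. Stereochemistry: C7/C8 from an Evans syn-aldol with the (R)-benzyl oxazolidinone; C6 from Felkin–Anh addition during ring closure; C1/C10 from Sharpless epoxidation with D-(−)-tartrate. The C4=C5 geometry comes from a decarboxylative elimination, the C1=C10 geometry from the Horner–Wadsworth–Emmons reaction.

Key step: step 19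

Remark: alkali-metal salts formed by simple deprotonation of a numbered compound are treated as forms of that compound; covalent boron, aluminium and chromium intermediates are numbered.

**Route**

Step 1
Reactants: 1 diethyl malonate; 2 3-bromo-1,1-dimethoxypropane
Product: 3 diethyl 2-(3,3-dimethoxypropyl)malonate
Conditions: NaH, THF/DMF, 0 → 60 °C
Reagents that add atoms: none
Why: Malonic ester alkylation (SN2 of the sodium enolate on a primary bromide) is routine and installs C1–C3 with C1 masked as a dimethyl acetal.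

Step 2
Reactants: 3 diethyl 2-(3,3-dimethoxypropyl)malonate
Product: 4 diethyl 2-(diiodomethyl)-2-(3,3-dimethoxypropyl)malonate
Conditions: NaH, Et2O, reflux; then CHI3, reflux
Reagents that add atoms: iodoform, IC(I)I
Why: The tertiary malonate anion takes up a CHI2 group from iodoform (capture of diiodocarbene and reprotonation), the established first stage of the iodoform route from monoalkylmalonates to 2-alkyl-3-iodoacrylic acids.

Step 3
Reactants: 4 diethyl 2-(diiodomethyl)-2-(3,3-dimethoxypropyl)malonate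
Product: 6 (2E)-2-(3,3-dimethoxypropyl)-3-iodoprop-2-enoic acid, via dipotassium malonate 5 (not isolated)
Conditions: KOH, EtOH/H2O (3:1), reflux; then 1 M HCl to pH 4, 0 °C
Reagents that add atoms: potassium hydroxide, [K+].[OH-]
Why: Saponification followed by decarboxylative anti-elimination of iodide (a Grob-type fragmentation) should give the E acid, iodine trans to the carboxyl group and cis to the C3 chain as in the well-known 2-methyl case, which is the C3/C5 cis relation of the later ring-cis C4=C5 bond.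

Step 4
Reactants: 6 (2E)-2-(3,3-dimethoxypropyl)-3-iodoprop-2-enoic acid
Product: 7 (2E)-2-(3,3-dimethoxypropyl)-3-iodoprop-2-en-1-ol
Conditions: LiAlH4, Et2O, 0 °C
Reagents that add atoms: none
Why: Hydride reduction of the carboxylic acid to the allylic alcohol at 0 °C leaves vinyl iodide and acetal untouched, as precedented for 3-iodo-2-methylacrylic acid.

Step 5
Reactants: 7 (2E)-2-(3,3-dimethoxypropyl)-3-iodoprop-2-en-1-ol
Product: 8 tert-butyl{[(2E)-2-(3,3-dimethoxypropyl)-3-iodoprop-2-en-1-yl]oxy}dimethylsilane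
Conditions: TBSCl, imidazole, DMF, 0 °C → rt
Reagents that add atoms: tert-butylchlorodimethylsilane, CC(C)(C)[Si](C)(C)Cl
Why: Standard silylation of a primary allylic alcohol, the TBS ether at C15 being chosen because it should survive every step up to the final fluoride treatment.

Step 6
Reactants: 8 tert-butyl{[(2E)-2-(3,3-dimethoxypropyl)-3-iodoprop-2-en-1-yl]oxy}dimethylsilane
Product: 9 (4E)-4-{[tert-butyl(dimethyl)silyl]oxymethyl}-5-iodopent-4-enal
Conditions: PPTS (cat.), acetone/H2O (10:1), rt
Reagents that add atoms: water, O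
Why: Acid-catalysed hydrolysis of an acyclic dimethyl acetal of an aliphatic aldehyde proceeds under pyridinium catalysis at room temperature, conditions under which a primary TBS ether is stable.

Step 7
Reactants: 10 2-iodoethanol
Product: 11 triethyl(2-iodoethoxy)silane
Conditions: TESCl, imidazole, CH2Cl2, 0 °C
Reagents that add atoms: chlorotriethylsilane, CC[Si](CC)(CC)Cl
Why: Routine silylation, TES being taken so that this oxygen (later C8) can be unmasked in the presence of the TBS ether at C15.

Step 8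
Reactants: 12 triethyl phosphonoacetate; 11 triethyl(2-iodoethoxy)silane
Product: 13 ethyl 2-(diethoxyphosphoryl)-4-(triethylsilyloxy)butanoate
Conditions: NaH, DMF, 0 °C; then 11, 60 °C
Reagents that add atoms: none
Why: C-Alkylation of the phosphonoacetate anion by a primary iodide is a standard way to α-substituted Horner–Wadsworth–Emmons reagents and brings in C8 and C9.

Step 9
Reactants: 13 ethyl 2-(diethoxyphosphoryl)-4-(triethylsilyloxy)butanoate; 9 (4E)-4-{[tert-butyl(dimethyl)silyl]oxymethyl}-5-iodopent-4-enal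
Product: 14 ethyl (2E,6E)-6-{[tert-butyl(dimethyl)silyl]oxymethyl}-7-iodo-2-[2-(triethylsilyloxy)ethyl]hepta-2,6-dienoate
Conditions: NaH, THF, 0 °C; then 9, 0 °C → rt
Reagents that add atoms: none
Why: Horner–Wadsworth–Emmons olefination of an unbranched aldehyde with an α-alkyl phosphonoacetate under equilibrating sodium conditions favours the E-enoate (ester trans to C2, so C2 cis to C9 as the ring-cis C1=C10 bond requires), and the minor Z isomer is to be removed by chromatography.

Step 10
Reactants: 14 ethyl (2E,6E)-6-{[tert-butyl(dimethyl)silyl]oxymethyl}-7-iodo-2-[2-(triethylsilyloxy)ethyl]hepta-2,6-dienoate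
Product: 15 (2E,6E)-6-{[tert-butyl(dimethyl)silyl]oxymethyl}-7-iodo-2-[2-(triethylsilyloxy)ethyl]hepta-2,6-dien-1-ol
Conditions: i-Bu2AlH (2.5 equiv), CH2Cl2, −78 °C
Reagents that add atoms: none
Why: 1,2-Reduction of the enoate by i-Bu2AlH at −78 °C gives the allylic alcohol (C14–OH) without affecting silyl ethers, vinyl iodide or olefin geometry.

Step 11
Reactants: 15 (2E,6E)-6-{[tert-butyl(dimethyl)silyl]oxymethyl}-7-iodo-2-[2-(triethylsilyloxy)ethyl]hepta-2,6-dien-1-ol
Product: 16 4-methoxybenzyl ether of 15 at the C1 oxygen (C14–OPMB)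
Conditions: NaH, PMBCl, Bu4NI (cat.), THF/DMF, 0 °C → rt
Reagents that add atoms: 4-methoxybenzyl chloride, COc1ccc(CCl)cc1
Why: Williamson etherification of the primary allylic alkoxide gives the PMB ether, which is orthogonal to both silyl ethers and is removed oxidatively just before the epoxidation.

Step 12
Reactants: 16 4-methoxybenzyl ether of 15
Product: 17 (3E,7E)-7-{[tert-butyl(dimethyl)silyl]oxymethyl}-8-iodo-3-{[(4-methoxybenzyl)oxy]methyl}octa-3,7-dien-1-ol
Conditions: PPTS (cat.), MeOH/CH2Cl2 (1:1), 0 °C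
Reagents that add atoms: none
Why: Acid-catalysed methanolysis removes a primary TES ether much faster than a primary TBS ether, so that only the C8 oxygen is set free.

Step 13
Reactants: 17 (3E,7E)-7-{[tert-butyl(dimethyl)silyl]oxymethyl}-8-iodo-3-{[(4-methoxybenzyl)oxy]methyl}octa-3,7-dien-1-ol
Product: 18 (3E,7E)-7-{[tert-butyl(dimethyl)silyl]oxymethyl}-8-iodo-3-{[(4-methoxybenzyl)oxy]methyl}octa-3,7-dienal
Conditions: Dess–Martin periodinane, NaHCO3, CH2Cl2, 0 °C; used at once
Reagents that add atoms: none
Why: Dess–Martin oxidation under buffered, non-basic conditions should give the β,γ-unsaturated aldehyde without moving the C1=C10 double bond into conjugation, provided it is used immediately without chromatography.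

Step 14
Reactants: 19 monomethyl succinate; 20 (R)-4-benzyl-1,3-oxazolidin-2-one
Product: 22 methyl 4-[(4R)-4-benzyl-2-oxo-1,3-oxazolidin-3-yl]-4-oxobutanoate, via mixed pivalic anhydride 21 (not isolated)
Conditions: t-BuCOCl, Et3N, THF, −20 °C; then 20, LiCl, −20 °C → rt
Reagents that add atoms: none
Why: N-Acylation of the oxazolidinone through the mixed pivalic anhydride (LiCl/Et3N variant) is the standard one-pot preparation of such imides and leaves the methyl ester untouched.

Step 15
Reactants: 22 methyl 4-[(4R)-4-benzyl-2-oxo-1,3-oxazolidin-3-yl]-4-oxobutanoate; 18 (3E,7E)-7-{[tert-butyl(dimethyl)silyl]oxymethyl}-8-iodo-3-{[(4-methoxybenzyl)oxy]methyl}octa-3,7-dienal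
Product: 25 methyl (3R,4S,6E,10E)-3-{[(4R)-4-benzyl-2-oxo-1,3-oxazolidin-3-yl]carbonyl}-10-{[tert-butyl(dimethyl)silyl]oxymethyl}-4-hydroxy-11-iodo-6-{[(4-methoxybenzyl)oxy]methyl}undeca-6,10-dienoate, via boron enolate 23 (not isolated), via boron aldolate 24 (not isolated)
Conditions: Bu2BOTf, i-Pr2NEt, CH2Cl2, −78 → 0 °C; then 18, −78 → −10 °C; pH 7 buffer, MeOH, 30% H2O2, 0 °C
Reagents that add atoms: none
Why: Evans syn-aldol reaction, in which the Z dibutylboron enolate of the imide reacts through a Zimmerman–Traxler chair on the enolate face away from the benzyl group of the (R)-auxiliary, setting C7 (R) and C8 (S) in the syn relation, while boron, unlike titanium, should not promote lactonisation of the aldolate onto the C12 ester.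

Step 16
Reactants: 25 the aldol above (C8–OH)
Product: 26 methyl (3R,4S,6E,10E)-3-{[(4R)-4-benzyl-2-oxo-1,3-oxazolidin-3-yl]carbonyl}-10-{[tert-butyl(dimethyl)silyl]oxymethyl}-11-iodo-6-{[(4-methoxybenzyl)oxy]methyl}-4-(triethylsilyloxy)undeca-6,10-dienoate
Conditions: TESOTf, 2,6-lutidine, CH2Cl2, −78 °C
Reagents that add atoms: triethylsilyl trifluoromethanesulfonate, CC[Si](CC)(CC)OS(=O)(=O)C(F)(F)F
Why: Silylation with the triflate at −78 °C caps the C8 hydroxyl at once, so that it cannot lactonise onto the C12 methyl ester, with a group that the final fluoride step removes easily.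

Step 17
Reactants: 26 the TES-protected imide
Product: 27 methyl (3R,4S,6E,10E)-10-{[tert-butyl(dimethyl)silyl]oxymethyl}-3-[(ethylsulfanyl)carbonyl]-11-iodo-6-{[(4-methoxybenzyl)oxy]methyl}-4-(triethylsilyloxy)undeca-6,10-dienoate
Conditions: EtSH, n-BuLi, THF, 0 °C; then 26, 0 °C
Reagents that add atoms: ethanethiol, CCS
Why: Thiolysis of the N-acyloxazolidinone by lithium ethanethiolate cleaves the exocyclic acyl group of hindered β-silyloxy imides selectively, releases the auxiliary and leaves the less electrophilic methyl ester in place.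

Step 18
Reactants: 27 the S-ethyl thioester
Product: 29 methyl (3R,4S,6E,10E)-10-{[tert-butyl(dimethyl)silyl]oxymethyl}-3-formyl-11-iodo-6-{[(4-methoxybenzyl)oxy]methyl}-4-(triethylsilyloxy)undeca-6,10-dienoate, via aluminium hemithioacetal 28 (not isolated)
Conditions: i-Bu2AlH (1.05 equiv), PhMe, −78 °C; aqueous work-up
Reagents that add atoms: none
Why: i-Bu2AlH adds once to the thioester at −78 °C to give a tetrahedral aluminium hemithioacetal that collapses to the aldehyde only on work-up, the thioester being more electrophilic than the methyl ester, so that one equivalent should reduce C6 alone without epimerising C7.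

Step 19
Reactants: 29 the open-chain iodo-diene aldehyde ester (C6 aldehyde, C5 iodide, C12 methyl ester)
Product: 32 (1(10)E,4E,6R,7S,8S)-15-(tert-butyldimethylsilyloxy)-14-(4-methoxybenzyloxy)-8-(triethylsilyloxy)germacra-1(10),4-dien-12,6-olide, via alkenylchromium dichloride 30 (not isolated), via ring-closed hydroxy ester 31 (not isolated)
Conditions: CrCl2 (10 equiv), NiCl2 (0.1 equiv), DMSO/THF, rt, 2 mM, slow addition of 29; aqueous work-up; then PPTS (cat.), PhMe, 40 °C
Reagents that add atoms: none
Why: CrCl2 reduces NiCl2 to zerovalent nickel, which inserts into the C5–I bond with retention, and transmetalation gives the alkenylchromium dichloride (trivalent chromium) that adds to the C6 aldehyde, the closest precedent being Nozaki–Hiyama–Kishi alkenyl iodide–aldehyde closures of medium and large rings. The carbocycle closes 10-exo-trig (C5 onto C6, carbonyl oxygen outside the ring) and the C6 alkoxide then closes the γ-lactone 5-exo-trig on the C12 methyl ester, the mild acid treatment completing this second closure. The new C6 stereocentre is controlled by C7: in the Felkin–Anh arrangement the C8 branch is the large group anti to the incoming C5 and the CH2CO2Me arm the medium group, which leads to 6R and hence to the trans-fused lactone. The step needs this facial selectivity and retention of the C4=C5 geometry; the first rests on the size difference of the two arms at C7 (partly opposed by the 1,3-effect of the C8 silyloxy group), the second on the configurational stability of alkenylnickel and alkenylchromium species, so that C3 and C6 end up cis on the double bond. High dilution and the tolerance of organochromium reagents for esters, silyl ethers and benzyl ethers secure the chemoselectivity.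

Step 20
Reactants: 32 the ten-membered diene fused to the trans-lactone
Product: 33 13-(dimethylamino) derivative of 32 (Mannich base; both C11 epimers)
Conditions: LiN(iPr)2, THF, −78 °C; then CH2=NMe2+ I−, −78 → 0 °C
Reagents that add atoms: N,N-dimethylmethyleneiminium iodide (Eschenmoser's salt), C=[N+](C)C.[I-]
Why: Mannich reaction of the lactone lithium enolate (C11 is the only enolisable position) with the preformed iminium salt is the first half of the Eschenmoser methylenation, and the C11 configuration is irrelevant.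

Step 21
Reactants: 33 the Mannich base
Product: 35 (1(10)E,4E,6R,7S,8S)-15-(tert-butyldimethylsilyloxy)-14-(4-methoxybenzyloxy)-8-(triethylsilyloxy)germacra-1(10),4,11(13)-trien-12,6-olide, via trimethylammonium iodide 34 (not isolated)
Conditions: MeI, THF, rt; then NaHCO3 (aq.), EtOAc, rt
Reagents that add atoms: none
Why: Exhaustive methylation and E1cB (Hofmann-type) elimination of trimethylamine under bicarbonate give the α-methylene lactone, a sequence well known for sesquiterpene lactones.

Step 22
Reactants: 35 the α-methylene lactone PMB ether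
Product: 36 (1(10)E,4E,6R,7S,8S)-15-(tert-butyldimethylsilyloxy)-14-hydroxy-8-(triethylsilyloxy)germacra-1(10),4,11(13)-trien-12,6-olide
Conditions: DDQ, CH2Cl2/pH 7 buffer (10:1), 0 °C
Reagents that add atoms: none
Why: Oxidative cleavage of the electron-rich PMB ether by DDQ in wet, buffered CH2Cl2 frees the C14 allylic alcohol while silyl ethers, olefins and the methylene lactone are inert.

Step 23
Reactants: 36 the C14 allylic alcohol
Product: 37 (1R,4E,6R,7S,8S,10R)-15-(tert-butyldimethylsilyloxy)-1,10-epoxy-14-hydroxy-8-(triethylsilyloxy)germacra-4,11(13)-dien-12,6-olide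
Conditions: Ti(OiPr)4, D-(−)-diisopropyl tartrate, t-BuOOH, 4 Å MS, CH2Cl2, −20 °C
Reagents that add atoms: tert-butyl hydroperoxide, CC(C)(C)OO
Why: Sharpless asymmetric epoxidation of an E-type 2,3-disubstituted allylic alcohol, in which the titanium–tartrate complex binds the C14 hydroxyl and, with the D-(−)-tartrate, delivers oxygen to the face that gives 1R,10R, the cis-addition keeping C2 and C9 cis on the oxirane, while the C4=C5 bond (no free allylic hydroxyl) and the electron-poor methylene lactone should not react.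

Step 24
Reactants: 37 the epoxy alcohol
Product: 38 (1R,4E,6R,7R,8S,10R)-1,10-epoxy-8,14,15-trihydroxygermacra-4,11(13)-dien-12,6-olide
Conditions: HF·pyridine, pyridine, THF, 0 °C
Reagents that add atoms: none
Why: Fluoride-mediated desilylation buffered with pyridine removes the secondary TES and the primary allylic TBS ether under conditions mild enough for the oxirane and the methylene lactone.

Step 25
Reactants: 38 the epoxy triol
Product: 39 (1R,4E,6R,7R,8S,10R)-1,10-epoxy-8,14-dihydroxy-15-oxogermacra-4,11(13)-dien-12,6-olide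
Conditions: MnO2, CH2Cl2, rt
Reagents that add atoms: none
Why: MnO2 oxidises only allylic alcohols, so that C15–OH (allylic to C4=C5) should give the enal while the epoxy alcohol at C14 and the secondary C8 hydroxyl remain.

Step 26
Reactants: 39 the dihydroxy enal
Product: 40 (1R,4E,6R,7R,8S,10R)-8,14-diacetoxy-1,10-epoxy-15-oxogermacra-4,11(13)-dien-12,6-olide (CNP0211286.1)
Conditions: Ac2O, pyridine, DMAP (cat.), CH2Cl2, 0 °C → rt
Reagents that add atoms: acetic anhydride, CC(=O)OC(C)=O
Why: DMAP-catalysed acetylation of the primary C14 and secondary C8 hydroxyls completes the target without touching any stereocentre.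

**Compound list**
1 | diethyl malonate | CCOC(=O)CC(=O)OCC | starting material
2 | 3-bromo-1,1-dimethoxypropane | COC(CCBr)OC | starting material
3 | diethyl 2-(3,3-dimethoxypropyl)malonate | CCOC(=O)C(CCC(OC)OC)C(=O)OCC | intermediate
4 | diethyl 2-(diiodomethyl)-2-(3,3-dimethoxypropyl)malonate | CCOC(=O)C(CCC(OC)OC)(C(I)I)C(=O)OCC | intermediate
5 | dipotassium 2-(diiodomethyl)-2-(3,3-dimethoxypropyl)malonate (not isolated) | COC(OC)CCC(C(I)I)(C(=O)[O-])C(=O)[O-].[K+].[K+] | intermediate
6 | (2E)-2-(3,3-dimethoxypropyl)-3-iodoprop-2-enoic acid | COC(OC)CC/C(C(=O)O)=C\I | intermediate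
7 | (2E)-2-(3,3-dimethoxypropyl)-3-iodoprop-2-en-1-ol | COC(OC)CC/C(CO)=C\I | intermediate
8 | tert-butyl{[(2E)-2-(3,3-dimethoxypropyl)-3-iodoprop-2-en-1-yl]oxy}dimethylsilane | COC(OC)CC/C(CO[Si](C)(C)C(C)(C)C)=C\I | intermediate
9 | (4E)-4-{[tert-butyl(dimethyl)silyl]oxymethyl}-5-iodopent-4-enal | O=CCC/C(CO[Si](C)(C)C(C)(C)C)=C\I | intermediate
10 | 2-iodoethanol | OCCI | starting material
11 | triethyl(2-iodoethoxy)silane | CC[Si](CC)(CC)OCCI | intermediate
12 | triethyl phosphonoacetate | CCOC(=O)CP(=O)(OCC)OCC | starting material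
13 | ethyl 2-(diethoxyphosphoryl)-4-(triethylsilyloxy)butanoate | CCOC(=O)C(CCO[Si](CC)(CC)CC)P(=O)(OCC)OCC | intermediate
14 | ethyl (2E,6E)-6-{[tert-butyl(dimethyl)silyl]oxymethyl}-7-iodo-2-[2-(triethylsilyloxy)ethyl]hepta-2,6-dienoate | CCOC(=O)/C(CCO[Si](CC)(CC)CC)=C/CC/C(CO[Si](C)(C)C(C)(C)C)=C\I | intermediate
15 | (2E,6E)-6-{[tert-butyl(dimethyl)silyl]oxymethyl}-7-iodo-2-[2-(triethylsilyloxy)ethyl]hepta-2,6-dien-1-ol | OC/C(CCO[Si](CC)(CC)CC)=C/CC/C(CO[Si](C)(C)C(C)(C)C)=C\I | intermediate
16 | 1-({[(2E,6E)-6-{[tert-butyl(dimethyl)silyl]oxymethyl}-7-iodo-2-[2-(triethylsilyloxy)ethyl]hepta-2,6-dien-1-yl]oxy}methyl)-4-methoxybenzene | COc1ccc(COC/C(CCO[Si](CC)(CC)CC)=C/CC/C(CO[Si](C)(C)C(C)(C)C)=C\I)cc1 | intermediate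
17 | (3E,7E)-7-{[tert-butyl(dimethyl)silyl]oxymethyl}-8-iodo-3-{[(4-methoxybenzyl)oxy]methyl}octa-3,7-dien-1-ol | COc1ccc(COC/C(CCO)=C/CC/C(CO[Si](C)(C)C(C)(C)C)=C\I)cc1 | intermediate
18 | (3E,7E)-7-{[tert-butyl(dimethyl)silyl]oxymethyl}-8-iodo-3-{[(4-methoxybenzyl)oxy]methyl}octa-3,7-dienal | COc1ccc(COC/C(CC=O)=C/CC/C(CO[Si](C)(C)C(C)(C)C)=C\I)cc1 | intermediate
19 | monomethyl succinate (4-methoxy-4-oxobutanoic acid) | COC(=O)CCC(=O)O | starting material
20 | (R)-4-benzyl-1,3-oxazolidin-2-one | O=C1N[C@H](Cc2ccccc2)CO1 | starting material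
21 | mixed anhydride of monomethyl succinate and pivalic acid (not isolated) | COC(=O)CCC(=O)OC(=O)C(C)(C)C | intermediate
22 | methyl 4-[(4R)-4-benzyl-2-oxo-1,3-oxazolidin-3-yl]-4-oxobutanoate | COC(=O)CCC(=O)N1[C@H](Cc2ccccc2)COC1=O | intermediate
23 | (Z)-dibutylboron enolate of 22 (not isolated) | COC(=O)C/C=C(\OB(CCCC)CCCC)N1[C@H](Cc2ccccc2)COC1=O | intermediate
24 | O-dibutylboron aldolate of 25 (not isolated) | COC(=O)C[C@@H](C(=O)N1[C@H](Cc2ccccc2)COC1=O)[C@@H](OB(CCCC)CCCC)C/C(COCc3ccc(OC)cc3)=C\CC/C(CO[Si](C)(C)C(C)(C)C)=C\I | intermediate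
25 | methyl (3R,4S,6E,10E)-3-{[(4R)-4-benzyl-2-oxo-1,3-oxazolidin-3-yl]carbonyl}-10-{[tert-butyl(dimethyl)silyl]oxymethyl}-4-hydroxy-11-iodo-6-{[(4-methoxybenzyl)oxy]methyl}undeca-6,10-dienoate | COC(=O)C[C@@H](C(=O)N1[C@H](Cc2ccccc2)COC1=O)[C@@H](O)C/C(COCc3ccc(OC)cc3)=C\CC/C(CO[Si](C)(C)C(C)(C)C)=C\I | intermediate
26 | 4-O-triethylsilyl ether of 25 | COC(=O)C[C@@H](C(=O)N1[C@H](Cc2ccccc2)COC1=O)[C@@H](O[Si](CC)(CC)CC)C/C(COCc3ccc(OC)cc3)=C\CC/C(CO[Si](C)(C)C(C)(C)C)=C\I | intermediate
27 | methyl (3R,4S,6E,10E)-10-{[tert-butyl(dimethyl)silyl]oxymethyl}-3-[(ethylsulfanyl)carbonyl]-11-iodo-6-{[(4-methoxybenzyl)oxy]methyl}-4-(triethylsilyloxy)undeca-6,10-dienoate | COC(=O)C[C@@H](C(=O)SCC)[C@@H](O[Si](CC)(CC)CC)C/C(COCc1ccc(OC)cc1)=C\CC/C(CO[Si](C)(C)C(C)(C)C)=C\I | intermediate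
28 | O-diisobutylaluminium S-ethyl hemithioacetal of 29 (not isolated; hemithioacetal carbon unassigned) | COC(=O)C[C@@H](C(O[Al](CC(C)C)CC(C)C)SCC)[C@@H](O[Si](CC)(CC)CC)C/C(COCc1ccc(OC)cc1)=C\CC/C(CO[Si](C)(C)C(C)(C)C)=C\I | intermediate
29 | methyl (3R,4S,6E,10E)-10-{[tert-butyl(dimethyl)silyl]oxymethyl}-3-formyl-11-iodo-6-{[(4-methoxybenzyl)oxy]methyl}-4-(triethylsilyloxy)undeca-6,10-dienoate | COC(=O)C[C@@H](C=O)[C@@H](O[Si](CC)(CC)CC)C/C(COCc1ccc(OC)cc1)=C\CC/C(CO[Si](C)(C)C(C)(C)C)=C\I | intermediate
30 | alkenylchromium dichloride from 29 (CrCl2 on C5 in place of iodine, trivalent chromium; not isolated) | COC(=O)C[C@@H](C=O)[C@@H](O[Si](CC)(CC)CC)C/C(COCc1ccc(OC)cc1)=C\CC/C(CO[Si](C)(C)C(C)(C)C)=C\[Cr](Cl)Cl | intermediate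
31 | methyl (1(10)E,4E,6R,7S,8S)-15-(tert-butyldimethylsilyloxy)-6-hydroxy-14-(4-methoxybenzyloxy)-8-(triethylsilyloxy)germacra-1(10),4-dien-12-oate (formed as its chromium alkoxide; not isolated) | COC(=O)C[C@H]1[C@H](O)/C=C(/CO[Si](C)(C)C(C)(C)C)CC/C=C(/COCc2ccc(OC)cc2)C[C@@H]1O[Si](CC)(CC)CC | intermediate
32 | (1(10)E,4E,6R,7S,8S)-15-(tert-butyldimethylsilyloxy)-14-(4-methoxybenzyloxy)-8-(triethylsilyloxy)germacra-1(10),4-dien-12,6-olide (both ring olefins cis within the ring, lactone trans-fused) | C1C(=O)O[C@@H]2/C=C(/CO[Si](C)(C)C(C)(C)C)CC/C=C(/COCc3ccc(OC)cc3)C[C@H](O[Si](CC)(CC)CC)[C@@H]12 | intermediate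
33 | 13-(dimethylamino) derivative of 32 (C11 epimers) | CN(C)CC1C(=O)O[C@@H]2/C=C(/CO[Si](C)(C)C(C)(C)C)CC/C=C(/COCc3ccc(OC)cc3)C[C@H](O[Si](CC)(CC)CC)[C@@H]12 | intermediate
34 | 13-(trimethylammonio) derivative of 32, iodide (C11 epimers; not isolated) | C[N+](C)(C)CC1C(=O)O[C@@H]2/C=C(/CO[Si](C)(C)C(C)(C)C)CC/C=C(/COCc3ccc(OC)cc3)C[C@H](O[Si](CC)(CC)CC)[C@@H]12.[I-] | intermediate
35 | (1(10)E,4E,6R,7S,8S)-15-(tert-butyldimethylsilyloxy)-14-(4-methoxybenzyloxy)-8-(triethylsilyloxy)germacra-1(10),4,11(13)-trien-12,6-olide | C=C1C(=O)O[C@@H]2/C=C(/CO[Si](C)(C)C(C)(C)C)CC/C=C(/COCc3ccc(OC)cc3)C[C@H](O[Si](CC)(CC)CC)[C@@H]12 | intermediate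
36 | (1(10)E,4E,6R,7S,8S)-15-(tert-butyldimethylsilyloxy)-14-hydroxy-8-(triethylsilyloxy)germacra-1(10),4,11(13)-trien-12,6-olide | C=C1C(=O)O[C@@H]2/C=C(/CO[Si](C)(C)C(C)(C)C)CC/C=C(/CO)C[C@H](O[Si](CC)(CC)CC)[C@@H]12 | intermediate
37 | (1R,4E,6R,7S,8S,10R)-15-(tert-butyldimethylsilyloxy)-1,10-epoxy-14-hydroxy-8-(triethylsilyloxy)germacra-4,11(13)-dien-12,6-olide | C=C1C(=O)O[C@@H]2/C=C(/CO[Si](C)(C)C(C)(C)C)CC[C@H]3O[C@@]3(CO)C[C@H](O[Si](CC)(CC)CC)[C@@H]12 | intermediate
38 | (1R,4E,6R,7R,8S,10R)-1,10-epoxy-8,14,15-trihydroxygermacra-4,11(13)-dien-12,6-olide | C=C1C(=O)O[C@@H]2/C=C(/CO)CC[C@H]3O[C@@]3(CO)C[C@H](O)[C@@H]12 | intermediate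
39 | (1R,4E,6R,7R,8S,10R)-1,10-epoxy-8,14-dihydroxy-15-oxogermacra-4,11(13)-dien-12,6-olide | C=C1C(=O)O[C@@H]2/C=C(/C=O)CC[C@H]3O[C@@]3(CO)C[C@H](O)[C@@H]12 | intermediate
40 | (1R,4E,6R,7R,8S,10R)-8,14-diacetoxy-1,10-epoxy-15-oxogermacra-4,11(13)-dien-12,6-olide (CNP0211286.1) | C=C1C(=O)O[C@@H]2/C=C(/C=O)CC[C@H]3O[C@@]3(COC(C)=O)C[C@H](OC(C)=O)[C@@H]12 | target

(The C7 descriptor changes between R and S along the route only because the CIP ranking of C6 against C8 changes with the oxygen substituents; the spatial arrangement is the same throughout.)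

**Step count and risks**

Total step count: 26. Longest linear sequence: 23 steps (1–6, 9–13, 15–26).

Step 19 is the most likely to fail. The strain of the cis,cis-cyclodecadiene transition state may erode Felkin control (or slow closure until the C–Cr bond is protonated), so that the alkoxide of the wrong C6 configuration forms and lactonises to the cis-fused ring. The fallback corrects C6 by an invertive C–O bond formation instead of by facial selectivity. It sets out from 29: the ring closure is run as before, and the cis-fused 6-epi lactone F1 is opened with LiOH in THF/H2O to the (6S)-hydroxy acid F2. F2 is relactonised under Mitsunobu conditions (PPh3, DIAD, toluene, high dilution) with inversion at the allylic C6, which comes back to the route at 32.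

Step 18 is the second risk. Hydride attack on the unhindered C12 methyl ester may compete with attack on the α-branched, more hindered thioester, or the aldehyde may be over-reduced. The fallback uses chelation-controlled reduction of a different acyl derivative. It sets out from thioester 27: silver-assisted aminolysis (AgOTf, MeNHOMe·HCl, i-Pr2NEt, THF) gives the Weinreb amide F3. Reduction of F3 with LiAlH4 at −78 °C stops at the chelated tetrahedral intermediate and is faster than ester reduction, as in aspartate-derived amide esters; work-up returns to the route at aldehyde 29.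

Step 23 is the third risk. The ten-membered ring and the fused lactone may hold the C1=C10 bond in a conformation that fits the titanium–tartrate–alkoxide assembly poorly, giving slow turnover or eroded facial selectivity. The fallback is a catalyst-controlled dioxirane epoxidation that needs no metal-bound hydroxyl. It sets out from PMB ether 35: Shi epoxidation (D-fructose-derived ketone, KHSO5, buffered MeCN/H2O, 0 °C) gives the epoxy PMB ether F4. For E-type trisubstituted olefins this catalyst should attack the same face as the D-(−)-tartrate system, and it should prefer the C1=C10 bond over the more electron-poor C4=C5 bond and the methylene lactone. DDQ as in step 22 then comes back to the route at epoxy alcohol 37.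

**Further compounds**
F1 | step 19 | (1(10)E,4E,6S,7S,8S)-15-(tert-butyldimethylsilyloxy)-14-(4-methoxybenzyloxy)-8-(triethylsilyloxy)germacra-1(10),4-dien-12,6-olide (cis-fused 6-epimer of 32) | C1C(=O)O[C@H]2/C=C(/CO[Si](C)(C)C(C)(C)C)CC/C=C(/COCc3ccc(OC)cc3)C[C@H](O[Si](CC)(CC)CC)[C@@H]12
F2 | step 19 | (1(10)E,4E,6S,7S,8S)-15-(tert-butyldimethylsilyloxy)-6-hydroxy-14-(4-methoxybenzyloxy)-8-(triethylsilyloxy)germacra-1(10),4-dien-12-oic acid | OC(=O)C[C@H]1[C@@H](O)/C=C(/CO[Si](C)(C)C(C)(C)C)CC/C=C(/COCc2ccc(OC)cc2)C[C@@H]1O[Si](CC)(CC)CC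
F3 | step 18 | methyl (3R,4S,6E,10E)-10-{[tert-butyl(dimethyl)silyl]oxymethyl}-11-iodo-3-[methoxy(methyl)carbamoyl]-6-{[(4-methoxybenzyl)oxy]methyl}-4-(triethylsilyloxy)undeca-6,10-dienoate | COC(=O)C[C@@H](C(=O)N(C)OC)[C@@H](O[Si](CC)(CC)CC)C/C(COCc1ccc(OC)cc1)=C\CC/C(CO[Si](C)(C)C(C)(C)C)=C\I
F4 | step 23 | (1R,4E,6R,7S,8S,10R)-15-(tert-butyldimethylsilyloxy)-1,10-epoxy-14-(4-methoxybenzyloxy)-8-(triethylsilyloxy)germacra-4,11(13)-dien-12,6-olide | C=C1C(=O)O[C@@H]2/C=C(/CO[Si](C)(C)C(C)(C)C)CC[C@H]3O[C@@]3(COCc4ccc(OC)cc4)C[C@H](O[Si](CC)(CC)CC)[C@@H]12
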